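**Proposed synthesis of CNP0192286.0 (compound 16) by an Alder–Rickert construction of ring B**

## The problem

Target 16 is a depside: two benzene rings, neither carrying a ring hydrogen, joined by an aryl ester between the carboxyl carbon of ring A and the C4 oxygen of ring B. There is no stereocenter, so the difficulty is purely regiochemical. Ring B (C1 CO2Me, C2 OMe, C3 Me, C4 O-acyl, C5 Me, C6 Me) has two oxygens in a 1,3-relationship that must end up different, and its last carbon substituent cannot be introduced by electrophilic substitution on a crowded, pentasubstituted ring. Ring A (C1′ carbonyl, C2′ OMe, C3′ Me, C4′ OH, C5′ Cl, C6′ Me) differs from commercial atraric acid 9 only by the chlorine, one O-methyl group and the state of the carboxyl group. The ester linking the rings has two ortho substituents on the acyl side and two on the phenol side, so it is slow to form. Once formed it is shielded, but as an aryl ester it will still not tolerate alkoxide, hydroxide or strong Lewis acids. The C5′–Cl bond will not tolerate hydrogenolysis, which restricts how the C4′ hydroxyl can be masked and released. The key step rests on the C2–C3–C4–C5 segment of ring B: with its two oxygens it is the diene of a 1-methoxy-3-siloxycyclohexa-1,3-diene that can be made from 2-methylcyclohexane-1,3-dione 1, and C1 and C6 with their ester and methyl groups are the two sp carbons of methyl but-2-ynoate 5.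

## Retrosynthesis

**16 from 15.** No skeletal bond is cut; the C4′ hydroxyl of 16 is traced back to the allyl ether 15. Allyl is preferred over benzyl, whose hydrogenolysis would endanger the C5′–Cl bond. It is preferred over silyl and acetal groups, which would not survive both the basic ester hydrolysis and the acidic coupling earlier in the ring A series. The forward step only needs a neutral, room-temperature allyl transfer catalysed by zerovalent palladium.

**15 from 13 and 8.** The acyl C–O bond of the depside is cut. This divides the molecule into two arenes of similar size, the ring A acid 13 and the ring B phenol 8, and makes the route convergent. The neighbouring option, keeping the ester and building one ring onto it, is less convergent and exposes an aryl ester to ring-forming conditions. The forward reaction must esterify a di-ortho-substituted acid with a di-ortho-substituted phenol. Activation of 13 as the mixed anhydride 14, which reacts through an acylium-like species, meets this demand.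

**8 from 7, and 7 from 4 and 5.** Phenol 8 is the desilylated form of aryl silyl ether 7. In 7 the ring B bonds C1–C2 and C5–C6 are cut, and a two-carbon bridge is notionally added between C2 and C5, which leads to the bicyclo[2.2.2]octadiene 6 and from there to diene 4 and alkynoate 5. This cut is preferred over any substitution chemistry on a preformed arene because all six substituents arrive already attached to the two partners. The two oxygens arrive differentiated as OMe and OSi, and no oxidation is needed since the bridge leaves as a volatile alkene. The precursors are a three-step diene and a commercial alkyne. The forward reaction must deliver the correct regiochemistry and proceed at a temperature the silyl dienol ether tolerates.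

**4 from 3, 3 from 2, 2 from 1.** The O–Si bond of 4 is cut to give enone 3. The C–CH3 bond at the α′ carbon of 3 is cut to give vinylogous ester 2, and the O–CH3 bond of 2 is cut to give the symmetrical dione 1. Each forward step is a standard operation on a vinylogous ester: enol etherification, kinetic α′-alkylation, and kinetic enolisation with O-silylation.

**13 from 12, 11, 10 and 9.** Ring A needs no skeletal disconnection, because atraric acid 9 already has every carbon in place. The acid 13 is traced back to methyl ester 12, its O-methyl group to the chelated phenol 11, its O-allyl group to diol 10, and the chlorine to 9. The order is set by chemoselectivity. Chlorination comes first, while no alkene is present and only C5′ is open. Allylation follows at the non-chelated hydroxyl, then methylation at the chelated one, with ester hydrolysis last.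

## Roads not taken

**Alternative 1:** Ring B is cut through C1–C6 and C2–C3 at the cyclohexanedione oxidation level. In the forward direction dimethyl malonate A1 undergoes methoxide-mediated Michael addition to (E)-4-methylhex-4-en-3-one A2, and the adduct closes by Claisen condensation to methyl 3,5,6-trimethyl-2,4-dioxocyclohexane-1-carboxylate A3. A3 must then be dehydrogenated to methyl 2,4-dihydroxy-3,5,6-trimethylbenzoate A4.
- Merits: cheap bulk reagents, no sealed tube, no moisture-sensitive intermediate, and the whole substituted carbocycle assembled in one flask. In robustness of materials and scalability this road is better than the chosen one.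
- Weak points: A2 is not a stock chemical, and conjugate addition to an enone substituted at both the α and β carbons is slow and reversible. A3 is two hydrogens short of an arene, and aromatisation needs an oxidant acting at C5/C6, whereas the most enolisable positions are C1 and C3. Arene A4 has two free hydroxyls, so a protect–methylate–deprotect sequence is still needed before the C4 oxygen can be acylated and the C2 oxygen can be a methyl ether.
- Comparison: against the cheaper inputs of this road, the chosen plan offers a redox-neutral aromatisation and oxygens that are already differentiated when the ring appears, which saves about three steps.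

**Alternative 2:** Here ring A is cut, through C1′–C6′ and C2′–C3′. The but-2-ynoate ester A5 of phenol 8 would react thermally with the ketene acetal diene 1,1-dimethoxy-2-methyl-3-(trimethylsilyloxy)buta-1,3-diene A6. Loss of methanol and desilylation would give the des-chloro depside A7, and chlorination at the only open position C5′ would give 16.
- Merits: the depside ester is formed from an unhindered alkynoic acid, the C4′ hydroxyl never needs a protecting group, and the chlorine enters last at the only free position. In convergence and protecting-group economy this road is better than the chosen one.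
- Weak points: it builds the ring that can be bought (all carbons of ring A are present in 9) and leaves ring B unsolved, because phenol 8 is still required. Diene A6 is a hydrolytically fragile ketene acetal that needs its own synthesis. A5 is an activated aryl ester, so acyl transfer to the nucleophilic diene, or conjugate addition without ring closure, can compete with cycloaddition.
- Comparison: the chosen plan uses a cycloaddition for ring B, which is not available from any commercial arene, and takes ring A from 9 by four conventional operations.

**Alternative 3:** Ring B is cut at the C6–CH3 and C1–CO2Me bonds. An amide base converts the aryl bromide A8 (Br at C6, H at C1, OMe at C2, OSi at C4) into the aryne. A methyl Grignard reagent adds at C6, away from the methoxy group, and the arylmagnesium at C1 is trapped with a chloroformate to give methyl 2-methoxy-3,5,6-trimethyl-4-(triisopropylsilyloxy)benzoate A9.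
- Merits: the chemistry stays aromatic, needs no thermolysis, places two adjacent substituents in one flask, and the oxygens are differentiated from the start. If A8 were at hand this would be the shortest way to ring B.
- Weak points: A8 is itself a pentasubstituted arene that needs regioselective bromination and differential O-protection of an unsymmetrical resorcinol. Three organometallic species share one flask, and the electrophile is also consumed by excess Grignard reagent. Lateral deprotonation of the ring methyl groups and protonation of the hindered aryl anion by the liberated amine both compete.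
- Comparison: the chosen plan has a diene whose two donors direct the regiochemistry the same way, and only one new C–C bond-forming event to control.

Key step: step 4

Remark on the chemistry: the target has no stereocenter; enone 3 and adduct 6 are chiral, are carried as racemates, and lose their stereocenters in steps 3 and 4.

## Route

**Step 1**
Reactants: 1 2-methylcyclohexane-1,3-dione
Product: 2 3-methoxy-2-methylcyclohex-2-en-1-one
Conditions: HC(OMe)3, MeOH, TsOH·H2O (cat.), reflux
Reagents that add atoms: trimethyl orthoformate, COC(OC)OC; methanol, CO
Why: Acid-catalysed enol etherification of a cyclic 1,3-dione (vinylogous esterification); the dione is symmetrical, so only one enol ether can form, and the orthoformate consumes the water.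

**Step 2**
Reactants: 2 3-methoxy-2-methylcyclohex-2-en-1-one
Product: 3 3-methoxy-2,6-dimethylcyclohex-2-en-1-one (racemic)
Conditions: LiN(iPr)2, THF, −78 °C; MeI, −78 → 0 °C
Reagents that add atoms: iodomethane, CI
Why: Stork–Danheiser alkylation: kinetic deprotonation of a vinylogous ester occurs at the α′ carbon and the cross-conjugated enolate is C-methylated; the new stereocenter is formed without control and is removed in step 3.

**Step 3**
Reactants: 3 3-methoxy-2,6-dimethylcyclohex-2-en-1-one
Product: 4 3-(tert-butyldimethylsilyloxy)-1-methoxy-2,4-dimethylcyclohexa-1,3-diene
Conditions: LiN(iPr)2, THF, −78 °C; tBuMe2SiCl, DMPU, −78 °C → rt; pentane, filtration, bulb-to-bulb distillation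
Reagents that add atoms: tert-butyldimethylsilyl chloride, CC(C)(C)[Si](C)(C)Cl
Why: Kinetic enolisation at the remaining α′ hydrogen followed by O-silylation, the standard preparation of 1-alkoxy-3-siloxycyclohexa-1,3-dienes from 3-alkoxycyclohexenones; the tert-butyldimethylsilyl group is chosen so that the dienol ether survives isolation and heating.

**Step 4**
Reactants: 4 3-(tert-butyldimethylsilyloxy)-1-methoxy-2,4-dimethylcyclohexa-1,3-diene; 5 methyl but-2-ynoate
Product: 7 methyl 4-(tert-butyldimethylsilyloxy)-2-methoxy-3,5,6-trimethylbenzoate, via bicyclo[2.2.2]octa-2,5-diene adduct 6 (not isolated)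
Conditions: neat 5 (3 equiv), Ar, sealed tube, 170 °C
Reagents that add atoms: none
Why: This is an Alder–Rickert arene synthesis, the known reaction of 1-alkoxy-3-siloxycyclohexa-1,3-dienes with acetylenic esters. The s-cis-locked, doubly oxygen-activated diene 4 adds to alkynoate 5 in a thermal, asynchronous [4+2] cycloaddition that forms C5–C6 and C1–C2 and gives adduct 6 with OMe and Me at the bridgeheads. Ring B therefore closes by intermolecular cycloaddition, both ring bonds forming in one step, and it becomes a benzene ring when the CH2–CH2 bridge of 6 leaves as ethene in a retro-[4+2] step driven by aromatisation and gas loss. The step needs regioselectivity, and the diene supplies it: the methoxy group through the diene and the siloxy group directly both raise the HOMO coefficient at the methyl-bearing silyl enol ether terminus, which bonds to the electrophilic β carbon of 5 and so places CO2Me next to OMe. Sterics do not oppose this, since both diene termini are substituted and neither orientation is less hindered. Product 7 has no stereocenter; the two bridgehead stereocenters of 6 form as a racemate and are erased. No oxygen is eliminated, so the C2 methyl ether and the C4 silyl ether emerge already differentiated.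

**Step 5**
Reactants: 7 methyl 4-(tert-butyldimethylsilyloxy)-2-methoxy-3,5,6-trimethylbenzoate
Product: 8 methyl 4-hydroxy-2-methoxy-3,5,6-trimethylbenzoate
Conditions: Bu4NF, THF, 0 °C; dilute aq. HCl
Reagents that add atoms: none
Why: Fluoride cleavage of an aryl silyl ether; the phenoxide is a good leaving group on silicon and the hindered methyl ester is untouched at 0 °C.

**Step 6**
Reactants: 9 atraric acid (methyl 2,4-dihydroxy-3,6-dimethylbenzoate)
Product: 10 methyl 5-chloro-2,4-dihydroxy-3,6-dimethylbenzoate
Conditions: SO2Cl2 (1.05 equiv), Et2O, 0 °C → rt
Reagents that add atoms: sulfuryl chloride, O=S(=O)(Cl)Cl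
Why: Electrophilic aromatic chlorination; C5 is the only unsubstituted ring position and is activated by the ortho and para hydroxyl groups, so regiochemistry is not in question and one equivalent of reagent limits over-chlorination.

**Step 7**
Reactants: 10 methyl 5-chloro-2,4-dihydroxy-3,6-dimethylbenzoate
Product: 11 methyl 4-(allyloxy)-5-chloro-2-hydroxy-3,6-dimethylbenzoate
Conditions: allyl bromide (1.1 equiv), K2CO3, acetone, reflux
Reagents that add atoms: allyl bromide, C=CCBr
Why: Williamson etherification selective for the C4 hydroxyl, which is the more acidic one (ortho chlorine, para carbonyl), whereas the C2 hydroxyl is hydrogen-bonded to the ester carbonyl and reacts only under more forcing conditions.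

**Step 8**
Reactants: 11 methyl 4-(allyloxy)-5-chloro-2-hydroxy-3,6-dimethylbenzoate
Product: 12 methyl 4-(allyloxy)-5-chloro-2-methoxy-3,6-dimethylbenzoate
Conditions: MeI (excess), K2CO3, DMF, 50 °C
Reagents that add atoms: iodomethane, CI
Why: Williamson methylation of the chelated phenol in a dipolar aprotic solvent; the allyl ether cannot undergo Claisen rearrangement at this temperature, and both of its ortho positions are blocked.

**Step 9**
Reactants: 12 methyl 4-(allyloxy)-5-chloro-2-methoxy-3,6-dimethylbenzoate
Product: 13 4-(allyloxy)-5-chloro-2-methoxy-3,6-dimethylbenzoic acid
Conditions: KOH, DMSO–H2O, 85 °C; then aq. HCl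
Reagents that add atoms: potassium hydroxide, [K+].[OH-]
Why: Saponification of a di-ortho-substituted methyl benzoate with poorly solvated hydroxide in aqueous DMSO, the usual medium for hindered benzoates of this type; the electron-rich aryl chloride is not activated towards substitution.

**Step 10**
Reactants: 13 4-(allyloxy)-5-chloro-2-methoxy-3,6-dimethylbenzoic acid; 8 methyl 4-hydroxy-2-methoxy-3,5,6-trimethylbenzoate
Product: 15 methyl 4-{[4-(allyloxy)-5-chloro-2-methoxy-3,6-dimethylbenzoyl]oxy}-2-methoxy-3,5,6-trimethylbenzoate, via aroyl trifluoroacetyl mixed anhydride 14 (not isolated)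
Conditions: (CF3CO)2O, toluene, rt (13 and the anhydride premixed, then 8)
Reagents that add atoms: none
Why: Trifluoroacetic anhydride-mediated depside esterification: acid 13 forms mixed anhydride 14, which in the trifluoroacetic acid released ionises towards an acylium ion stabilised by the ortho and para alkoxy groups, and this small, linear electrophile is captured by the hindered phenol 8. Neither ring has a free position, so Friedel–Crafts acylation cannot compete.

**Step 11**
Reactants: 15 methyl 4-{[4-(allyloxy)-5-chloro-2-methoxy-3,6-dimethylbenzoyl]oxy}-2-methoxy-3,5,6-trimethylbenzoate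
Product: 16 methyl 4-[(5-chloro-4-hydroxy-2-methoxy-3,6-dimethylbenzoyl)oxy]-2-methoxy-3,5,6-trimethylbenzoate (CNP0192286.0)
Conditions: Pd(PPh3)4 (5 mol %), morpholine, THF, rt; dilute aq. HCl
Reagents that add atoms: none
Why: Tsuji–Trost deallylation: zerovalent palladium ionises the allyl aryl ether to a π-allyl complex and an acidic phenoxide, and morpholine takes up the allyl group. The aryl chloride does not undergo oxidative addition with this catalyst at room temperature, and the two shielded esters are inert to the amine.

## Compound list

1 | 2-methylcyclohexane-1,3-dione | CC1C(=O)CCCC1=O | starting material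
2 | 3-methoxy-2-methylcyclohex-2-en-1-one | COC1=C(C)C(=O)CCC1 | intermediate
3 | 3-methoxy-2,6-dimethylcyclohex-2-en-1-one (racemic) | COC1=C(C)C(=O)C(C)CC1 | intermediate
4 | 3-(tert-butyldimethylsilyloxy)-1-methoxy-2,4-dimethylcyclohexa-1,3-diene | COC1=C(C)C(O[Si](C)(C)C(C)(C)C)=C(C)CC1 | intermediate
5 | methyl but-2-ynoate | CC#CC(=O)OC | starting material
6 | methyl 5-(tert-butyldimethylsilyloxy)-1-methoxy-3,4,6-trimethylbicyclo[2.2.2]octa-2,5-diene-2-carboxylate (racemic; bridgehead configurations fixed by the bicycle) | COC(=O)C1=C(C)C2(C)CCC1(OC)C(C)=C2O[Si](C)(C)C(C)(C)C | intermediate (not isolated)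
7 | methyl 4-(tert-butyldimethylsilyloxy)-2-methoxy-3,5,6-trimethylbenzoate | COC(=O)c1c(C)c(C)c(O[Si](C)(C)C(C)(C)C)c(C)c1OC | intermediate
8 | methyl 4-hydroxy-2-methoxy-3,5,6-trimethylbenzoate | COC(=O)c1c(C)c(C)c(O)c(C)c1OC | intermediate
9 | atraric acid (methyl 2,4-dihydroxy-3,6-dimethylbenzoate) | COC(=O)c1c(C)cc(O)c(C)c1O | starting material
10 | methyl 5-chloro-2,4-dihydroxy-3,6-dimethylbenzoate | COC(=O)c1c(C)c(Cl)c(O)c(C)c1O | intermediate
11 | methyl 4-(allyloxy)-5-chloro-2-hydroxy-3,6-dimethylbenzoate | COC(=O)c1c(C)c(Cl)c(OCC=C)c(C)c1O | intermediate
12 | methyl 4-(allyloxy)-5-chloro-2-methoxy-3,6-dimethylbenzoate | COC(=O)c1c(C)c(Cl)c(OCC=C)c(C)c1OC | intermediate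
13 | 4-(allyloxy)-5-chloro-2-methoxy-3,6-dimethylbenzoic acid | OC(=O)c1c(C)c(Cl)c(OCC=C)c(C)c1OC | intermediate
14 | 4-(allyloxy)-5-chloro-2-methoxy-3,6-dimethylbenzoic trifluoroacetic anhydride | O=C(OC(=O)C(F)(F)F)c1c(C)c(Cl)c(OCC=C)c(C)c1OC | intermediate (not isolated)
15 | methyl 4-{[4-(allyloxy)-5-chloro-2-methoxy-3,6-dimethylbenzoyl]oxy}-2-methoxy-3,5,6-trimethylbenzoate | COC(=O)c1c(C)c(C)c(OC(=O)c2c(C)c(Cl)c(OCC=C)c(C)c2OC)c(C)c1OC | intermediate
16 | methyl 4-[(5-chloro-4-hydroxy-2-methoxy-3,6-dimethylbenzoyl)oxy]-2-methoxy-3,5,6-trimethylbenzoate | COC(=O)c1c(C)c(C)c(OC(=O)c2c(C)c(Cl)c(O)c(C)c2OC)c(C)c1OC | target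

## Step count and risks

Total step count: 11. Longest linear sequence: 7 steps (steps 1, 2, 3, 4, 5, 10, 11); the ring A arm contributes steps 6–9 and joins at step 10.

**Step 4 (key step).** The most likely failure is slow cycloaddition. Both new bonds join fully substituted carbons and the dienophile is a β-alkyl alkynoate. At the temperature required, protodesilylation of the diene back to the enone, or oligomerisation of the alkyne, could overtake the addition. The fallback gives up the cycloaddition and makes ring B from the arene pool. It sets out from atraric acid 9 and returns at phenol 8.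
- Formylation of 9 at its only free position with Cl2CHOMe and TiCl4 (Rieche formylation) should give methyl 5-formyl-2,4-dihydroxy-3,6-dimethylbenzoate F1.
- Ionic hydrogenation of the hydroxy-activated aldehyde with Et3SiH in CF3CO2H should give methyl 2,4-dihydroxy-3,5,6-trimethylbenzoate F2.
- Benzylation of the non-chelated hydroxyl (benzyl bromide, K2CO3, acetone) should give methyl 4-(benzyloxy)-2-hydroxy-3,5,6-trimethylbenzoate F3.
- Methylation of the chelated hydroxyl (MeI, K2CO3, DMF) should give methyl 4-(benzyloxy)-2-methoxy-3,5,6-trimethylbenzoate F4.
- Hydrogenolysis (H2, Pd on carbon) should release 8; ring B carries no halogen, so this is safe.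

**Step 3.** The remaining α′ hydrogen is tertiary, so enolisation may be incomplete or diverted to the γ position. C-silylation and hydrolysis of the dienol ether during isolation are further risks. The fallback moves the silylation ahead of the methyl group and adds that methyl group on the arene. It sets out from enone 2 and returns at phenol 8.
- Kinetic enolisation of 2 at its secondary α′ position and silylation should give 3-(tert-butyldimethylsilyloxy)-1-methoxy-2-methylcyclohexa-1,3-diene F5.
- The Alder–Rickert reaction of F5 with 5, now at an unsubstituted diene terminus, should give methyl 4-(tert-butyldimethylsilyloxy)-2-methoxy-3,6-dimethylbenzoate F6.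
- Fluoride should give methyl 4-hydroxy-2-methoxy-3,6-dimethylbenzoate F7.
- Magnesium-mediated ortho-formylation (MgCl2, Et3N, paraformaldehyde) at the only open position should give methyl 5-formyl-4-hydroxy-2-methoxy-3,6-dimethylbenzoate F8.
- Reduction of the formyl group with Et3SiH in CF3CO2H should give 8.

**Step 10.** Acyl transfer to a phenol flanked by two methyl groups may be slow, and reversible O-trifluoroacetylation of 8 may consume the activator. The fallback replaces the acid-mediated acylium route with a base-mediated one. It sets out from acid 13 and returns at 15. Oxalyl chloride with catalytic DMF should convert 13 into 4-(allyloxy)-5-chloro-2-methoxy-3,6-dimethylbenzoyl chloride F9, which is then added to the sodium phenoxide of 8 (NaH, THF, rt to reflux).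

**Step 9.** Hydroxide attack on the shielded ester carbonyl may be slow, and under prolonged heating in a basic dipolar medium the allyl ether may isomerise to a propenyl ether. The fallback avoids acyl substitution by a redox detour. It sets out from ester 12 and returns at acid 13.
- LiAlH4 in THF should reduce 12 to [4-(allyloxy)-5-chloro-2-methoxy-3,6-dimethylphenyl]methanol F10.
- MnO2 in CH2Cl2 should oxidise F10 to 4-(allyloxy)-5-chloro-2-methoxy-3,6-dimethylbenzaldehyde F11.
- Pinnick oxidation (NaClO2, NaH2PO4, 2-methylbut-2-ene, tBuOH–H2O) should give 13; the alkene scavenger protects the allyl group.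

## Further compounds

F1 | step 4 | methyl 5-formyl-2,4-dihydroxy-3,6-dimethylbenzoate | COC(=O)c1c(C)c(C=O)c(O)c(C)c1O
F2 | step 4 | methyl 2,4-dihydroxy-3,5,6-trimethylbenzoate | COC(=O)c1c(C)c(C)c(O)c(C)c1O
F3 | step 4 | methyl 4-(benzyloxy)-2-hydroxy-3,5,6-trimethylbenzoate | COC(=O)c1c(C)c(C)c(OCc2ccccc2)c(C)c1O
F4 | step 4 | methyl 4-(benzyloxy)-2-methoxy-3,5,6-trimethylbenzoate | COC(=O)c1c(C)c(C)c(OCc2ccccc2)c(C)c1OC
F5 | step 3 | 3-(tert-butyldimethylsilyloxy)-1-methoxy-2-methylcyclohexa-1,3-diene | COC1=C(C)C(O[Si](C)(C)C(C)(C)C)=CCC1
F6 | step 3 | methyl 4-(tert-butyldimethylsilyloxy)-2-methoxy-3,6-dimethylbenzoate | COC(=O)c1c(C)cc(O[Si](C)(C)C(C)(C)C)c(C)c1OC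
F7 | step 3 | methyl 4-hydroxy-2-methoxy-3,6-dimethylbenzoate | COC(=O)c1c(C)cc(O)c(C)c1OC
F8 | step 3 | methyl 5-formyl-4-hydroxy-2-methoxy-3,6-dimethylbenzoate | COC(=O)c1c(C)c(C=O)c(O)c(C)c1OC
F9 | step 10 | 4-(allyloxy)-5-chloro-2-methoxy-3,6-dimethylbenzoyl chloride | COc1c(C)c(OCC=C)c(Cl)c(C)c1C(Cl)=O
F10 | step 9 | [4-(allyloxy)-5-chloro-2-methoxy-3,6-dimethylphenyl]methanol | COc1c(C)c(OCC=C)c(Cl)c(C)c1CO
F11 | step 9 | 4-(allyloxy)-5-chloro-2-methoxy-3,6-dimethylbenzaldehyde | COc1c(C)c(OCC=C)c(Cl)c(C)c1C=O
A1 | alternative 1 | dimethyl malonate | COC(=O)CC(=O)OC
A2 | alternative 1 | (E)-4-methylhex-4-en-3-one | C/C=C(\C)C(=O)CC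
A3 | alternative 1 | methyl 3,5,6-trimethyl-2,4-dioxocyclohexane-1-carboxylate (mixture of diastereomers and enol forms) | COC(=O)C1C(C)C(C)C(=O)C(C)C1=O
A4 | alternative 1 | methyl 2,4-dihydroxy-3,5,6-trimethylbenzoate | COC(=O)c1c(C)c(C)c(O)c(C)c1O
A5 | alternative 2 | methyl 4-(but-2-ynoyloxy)-2-methoxy-3,5,6-trimethylbenzoate | CC#CC(=O)Oc1c(C)c(C)c(C(=O)OC)c(OC)c1C
A6 | alternative 2 | 1,1-dimethoxy-2-methyl-3-(trimethylsilyloxy)buta-1,3-diene | COC(OC)=C(C)C(=C)O[Si](C)(C)C
A7 | alternative 2 | methyl 4-[(4-hydroxy-2-methoxy-3,6-dimethylbenzoyl)oxy]-2-methoxy-3,5,6-trimethylbenzoate | COC(=O)c1c(C)c(C)c(OC(=O)c2c(C)cc(O)c(C)c2OC)c(C)c1OC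
A8 | alternative 3 | (3-bromo-5-methoxy-2,6-dimethylphenoxy)triisopropylsilane | COc1cc(Br)c(C)c(O[Si](C(C)C)(C(C)C)C(C)C)c1C
A9 | alternative 3 | methyl 2-methoxy-3,5,6-trimethyl-4-(triisopropylsilyloxy)benzoate | COC(=O)c1c(C)c(C)c(O[Si](C(C)C)(C(C)C)C(C)C)c(C)c1OC
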